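Readings and results are calculated on assumed constants.

A straight line from a first reading is the trap here. In Wednesday's run the first reading, carried on to 5.3 min, promises 32.9 mM of target, more than the 24.9 mM actually read. The curve is better replaced by its mean, κ = ln(S₀/(S₀ − P))/(C₀t), where S₀ is the starting material charged, P the target read at time t, and C₀ the catalyst charged. Thursday's last reading gives 544 M⁻¹ min⁻¹ for κ, the mean pseudo-first-order constant of the starting material per unit of catalyst. The averaging costs little in Thursday's run, whose reading at 2.6 min gives 541 M⁻¹ min⁻¹.

| flask | starting material | reagent | catalyst | time |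
|---|---|---|---|---|
| Wednesday's | 50.0 mM | 150 mM | 0.250 mM |  |
| Thursday's | 30.0 mM | 130 mM | 0.250 mM |  |
| Monday's | 50.0 mM | 150 mM | 0.130 mM |  |
| Saturday's | 100 mM | 150 mM | 0.250 mM |  |
| Friday's | 25.0 mM | 150 mM | 0.750 mM | 5.3 min |

| Wednesday's run: time / min | Wednesday's run: [target] / mM | Thursday's run: time / min | Thursday's run: [target] / mM | Monday's run: time / min | Monday's run: [target] / mM | Saturday's run: time / min | Saturday's run: [target] / mM |
|---|---|---|---|---|---|---|---|
| 0.66 | 4.1 | 0.66 | 3.2 | 0.66 | 2.3 | 0.66 | 6.5 |
| 1.3 | 8.0 | 1.3 | 5.3 | 1.3 | 4.1 | 1.3 | 11.7 |
| 2.0 | 11.7 | 2.0 | 7.6 | 2.0 | 6.1 | 2.0 | 17.2 |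
| 2.6 | 14.3 | 2.6 | 8.9 | 2.6 | 7.8 | 2.6 | 22.8 |
| 3.3 | 17.7 | 3.3 | 11.2 | 3.3 | 10.2 | 3.3 | 27.9 |
| 4.0 | 19.8 | 4.0 | 13.1 | 4.0 | 11.8 | 4.0 | 32.9 |
| 4.6 | 22.9 | 4.6 | 14.3 | 4.6 | 13.8 | 4.6 | 36.7 |
| 5.3 | 24.9 | 5.3 | 15.4 | 5.3 | 15.2 | 5.3 | 41.0 |

(scatter of a reading: 0.3 mM)

- Overall: starting material + reagent -> target, with catalyst as catalyst.
- Constant volume, constant temperature.
- What is held in complexes is read along with the free species.
- "The second partner" is reagent.
- An order is taken over about fifteen percent of the charge, up and down.

* the exponent of [reagent] in the starting rate at the charge of the Wednesday's run (at the point where two percent of the starting material have become target)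
* the exponent of [starting material] in the starting rate at the charge of the Wednesday's run (at the point where two percent of the starting material have become target) (one fixed amount of target, the same in the runs compared)
* the Thursday's run starts with 20.0 mM less of starting material and of reagent than the Wednesday's run, and with no target. Compared where both hold the same amount of starting material, once fifteen percent of what the Thursday's run was charged with has turned into target, is the Thursday's run faster, slower or alike (within a tenth)?
* target in the Friday's run at 5.3 min, as a share of the starting material charged
* which of these the readings show (the second partner is lost in pairs / the second partner kills the catalyst / the two partners rest in a complex / the catalyst dies by itself)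

Catalyst comes first. If the rate follows the catalyst, κ should not move when the catalyst changes. Monday's run holds about half of Wednesday's catalyst, and its κ is 526 M⁻¹ min⁻¹ against 520 M⁻¹ min⁻¹ in Wednesday's.

Starting material is next. A strict first order in starting material would leave κ alone, but Saturday's run, charged with twice Wednesday's amount, falls to 398 M⁻¹ min⁻¹, lower than Wednesday's. Thursday's κ sits slightly higher, in a run that differs from Wednesday's in both partners.

Reagent is lower only in Thursday's run, which also holds less starting material, so Thursday's κ carries both changes at once.

Friday's run has less starting material than Thursday's and more reagent. Of the charges of starting material in the runs with readings, Thursday's is the smallest and stands closest to Friday's, so my reckoning uses Thursday's κ as it stands. With 0.750 mM of catalyst over 5.3 min, the exponent κC₀t is 2.16, and this reckoning gives 88.5 % of the charge as target.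

The forecast stands higher, at 90 % (range 84 % to 95 %), with orders of 0.25 in reagent and 0.65 in starting material, Thursday's run alike, and the verdict that the two partners rest in a complex: “The partners evidently rest bound.”

Friday's run gives 91.3 %, the orders are 0.55 in reagent and 0.75 in starting material, Thursday's run is alike, and the two partners rest in a complex.

    catalyst + starting material ⇌ catalyst-substrate complex, settled at all times (9.860 M⁻¹)
    catalyst-substrate complex + reagent → target + catalyst + by-product (1386 M⁻¹ min⁻¹)
    starting material + reagent ⇌ idle substrate-reagent adduct, settled at all times (13.70 M⁻¹)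

Friday's own κ comes to 614 M⁻¹ min⁻¹, above Thursday's. Thursday's κ also carries to Monday's run, where ln(2)/(κC₀) gives 9.81 min, later than that run's last reading at 5.3 min. Monday's run reaches half of its charge as target at 9.98 min.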